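Flavan numbering is used: upper unit rings A, C, B; lower unit rings D, F, E. Compound numbers are those of the list after the steps; 13 is fragment 1, 30 is fragment 2, 35 is the benzannulation product, 37 is the target.

## Analysis of the target

Target 37 is a profisetinidin dimer: a 5-deoxyflavan-3-ol (rings A, C, B; oxygen at C7, C3', C4') is bonded through C4 to C6 of a catechin unit (rings D, F, E). It has five stereocentres. In the upper unit C2 (R), C3 (S) and C4 (R) carry ring B, the hydroxyl and ring D in a 2,3-trans-3,4-cis arrangement; in the lower unit C2(F) (R) and C3(F) (S) are trans, and no ring relates the two sets, so they have to be set independently. The molecule carries eight phenolic hydroxyls that oxidise readily, benzylic ether bonds at both C2 atoms, and an interflavan C4–C6(D) bond that acid cleaves; hindered rotation about this bond should give rotamers. Two things make the synthesis hard: ring D of a catechin is nucleophilic at C6 and at C8, so coupling at C4 gives regioisomers, and a flavan C4 cation is attacked mainly anti to the C3 oxygen, which leads to 3,4-trans and not to the 3,4-cis relationship needed here. The strategy rests on the pattern of ring D: C6(D), which bears C4, lies between the oxygen-bearing C5(D) and C7(D) and para to C8a(D)–O1(F), while C4a(D) and C8a(D) are shared with ring F. This is the pattern of a resorcinol formed from a vinylketene whose alkene is the C8a(D)=C4a(D) enol ether of ring F and a siloxyalkyne that carries the flavan C4, so ring D can be grown around the C4 substituent instead of being attached to it.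

## Retrosynthetic reasoning

**Protecting groups.** 37 is traced to 36 by hydrogenolysis of seven benzyl ethers and 36 to 35 by removal of one aryl silyl ether. No skeletal bond is cut. Benzyl groups are chosen because their removal is neutral and spares the acid-labile interflavan bond.

**Ring D (key disconnection).** In 35 the bonds C5(D)–C6(D) and C7(D)–C8(D) are cut. This divides ring D between siloxyalkyne 13 (C6 and C7) and the ring-fused cyclobutenone 30 (C5, C8, C8a, C4a). The cut is not made at C4–C6(D), because that bond would have to be formed by attack of an arene on a C4 cation, with the regiochemical and stereochemical problems named above. What is gained is that every substituent of ring D is fixed by atom mapping and that both flavan units arrive with all five stereocentres in place. The forward reaction has to open 30 to vinylketene 31, join it to 13 with the ketene carbon on the alkyne carbon remote from oxygen (32), and carry 32 through ring opening (33) and ring closure (34) to the phenol.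

**Fragment 13.** The ynol silyl ether is traced to terminal alkyne 11 (through ynolate 12), and the two benzyl ethers of 11 to diol 10. Both steps only change oxygen substituents and leave C4 untouched.

**Ring C.** In 10 the O1–C2 bond is cut, giving tetraol 9, which comes from 8 by loss of two sulfonates and the C-silyl group. The cut is placed at C2 because its 3,4-bis(benzyloxy)phenyl group lets this carbon ionise under mild acid, whereas C3 and C4 must not be disturbed. The forward ring closure has to place ring B trans to O3, and it can do so whichever configuration C2 has in 9.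

**C4.** In 8 the bond from C4 to the alkyne is cut, giving epoxy alcohol 6 and alkyne 7. Backside opening of a trans epoxide at its benzylic carbon turns the epoxide geometry into the 3,4-cis relationship, which a cation at C4 would not give. The two sulfonates on ring A exist for this step: they make the ring electron-poor, so that the epoxide opens by SN2 and not through a benzylic cation.

**Chain of fragment 13.** 6 comes from epoxy ketone 5 by carbonyl reduction, 5 from enone 4 by catalytic asymmetric epoxidation, and 4 from aldehyde 2 and methyl ketone 3 by aldol condensation (C3–C4 bond). 2 is the bis-sulfonate of 1. The enone route gives the epoxide in one catalytic step without a kinetic resolution.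

**Fragment 30.** The O1(F)–C8a(D) bond is cut, giving alcohol 29 (from silyl ether 28); the forward step is an alkoxy exchange on a vinylogous ester and does not touch the C2(F)–O bond. The four-membered ring of 28 is cut across C5(D)–C8(D) and C4a(D)–C8a(D) into ketene 27 and alkyne 25, and 27 comes from acid 24 through chloride 26. Cycloaddition is preferred to C-alkylation of a preformed four-membered vinylogous ester, whose enolate would be a cyclobutadiene-type anion.

**Stereocentres of ring F.** 24 is the opened and silylated form of lactone 21, the benzyl ether of 20. In 20 the lactone C–O bond at the benzylic carbon is cut, giving epoxy acid 19 (from ester 18). Opening the trans epoxide with inversion gives the trans relationship of C2(F) and C3(F) and at the same time tells the two oxygens apart. 18 comes from E-alkene 17 by reagent-controlled epoxidation, 17 from allylic alcohol 15 by [3,3] rearrangement through 16, and 15 from aldehyde 14.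

## Alternatives that were turned down

**Alternative 1:** The O1–C2 bond of ring C is cut. In the forward step the ring A phenol of epoxide A2 opens the trans C2–C3 epoxide at C2 with inversion under pyridinium p-toluenesulfonate and gives A1 with the 2,3-trans relationship and a free C3 hydroxyl. For it: the closure is stereospecific and mild, and as a single step it is less risky than a thermal union of two large fragments; on that point it is stronger than the chosen route. Against it: A2 must already contain the C4–C6(D) bond with C4 configured, a diarylmethine centre between two electron-rich rings that has to be made without help from ring C. The bromine at C8(D) of A1 is there only to block the competing position, so the regiochemical problem is moved and not solved, and it costs steps to introduce and remove. The epoxide of A2 lies next to a 3,4-dialkoxyphenyl group and is acid-labile. The chosen strategy offers instead a C4 centre set by SN2 on a small molecule (step 5) and a ring D whose substitution cannot come out wrongly.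

**Alternative 2:** The O1(F)–C2(F) bond is cut. In the forward step the C8a(D) phenol of chalcone A4 adds to the enone under a cinchona-derived thiourea of the appropriate handedness and gives flavanone A3. For it: A4 comes from a simple aldol condensation, the catalyst is cheap, and the conditions are mild; in the ease of making its precursor it is stronger than the chosen route. Against it: A3 lacks the C3(F) hydroxyl and has a carbonyl at C4(F), so hydroxylation trans to the aryl group and deoxygenation must follow, several steps of which the reductive ones endanger the interflavan bond. The oxa-Michael addition of simple hydroxychalcones is reversible, which erodes the new centre. The phenols at C5(D) and C8a(D) both flank the acyl group and must be told apart, or the 4-to-8 isomer forms. The C4–C6(D) bond with its 3,4-cis geometry is again assumed to exist. The chosen strategy brings both ring F centres in 30 at the final oxidation level.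

**Alternative 3:** The C3(F)=C4(F) double bond is cut. In the forward step diene A6 undergoes ring-closing metathesis with (H2IMes)(PCy3)Cl2Ru=CHPh (second-generation Grubbs catalyst) and gives 2H-chromene A5. For it: this closure is probably the most dependable key step of the four, and because C4a(D) and C8(D) are equivalent in a ring D that carries the same ether on O5 and O7, the vinyl group can be placed without a regiochemical problem; on both points it is stronger than the chosen route. Against it: A6 needs O-alkylation of a hindered phenol with a secondary electrophile that is both benzylic and allylic, where SN1, SN2' and Claisen rearrangement compete with the stereospecific path. After A5, hydroboration–oxidation and benzylation are still needed, so the C3(F) centre is set late under substrate control. The interflavan bond is once more assumed. The chosen strategy forms ring D and the interflavan connectivity in one step and leaves only deprotection afterwards.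

Key step: step 17

Remark: 28, 29 and 30 are carried as mixtures of both configurations at the cyclobutenone C4 (the ring-fusion carbon of 30), because this carbon becomes aromatic C4a(D) in step 17; 3 and 25 are taken as commercial.

## Steps

Step 1
Reactants: 1 2,4-dihydroxybenzaldehyde
Product: 2 4-formyl-1,3-phenylene bis(4-methylbenzenesulfonate)
Conditions: TsCl (2.4 equiv), Et3N, DMAP (cat.), CH2Cl2, 0 °C → rt
Reagents that add atoms: 4-methylbenzenesulfonyl chloride, Cc1ccc(cc1)S(=O)(=O)Cl
Why: Sulfonylation of both phenols. The two sulfonates make ring A electron-poor, so that the benzylic epoxide of 5 and 6 is stable and opens by SN2 in step 5; both are removed together in step 6.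

Step 2
Reactants: 2 4-formyl-1,3-phenylene bis(4-methylbenzenesulfonate); 3 1-[3,4-bis(benzyloxy)phenyl]ethan-1-one
Product: 4 4-{(1E)-3-[3,4-bis(benzyloxy)phenyl]-3-oxoprop-1-en-1-yl}-1,3-phenylene bis(4-methylbenzenesulfonate)
Conditions: LiOH·H2O (cat.), EtOH/THF, rt
Reagents that add atoms: none
Why: Claisen–Schmidt condensation of the methyl ketone enolate with the electron-poor aldehyde; E1cB dehydration gives the E-enone. Catalytic base at room temperature should spare the aryl sulfonates.

Step 3
Reactants: 4 the E-enone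
Product: 5 [3,4-bis(benzyloxy)phenyl]{(2S,3R)-3-[2,4-bis(tosyloxy)phenyl]oxiran-2-yl}methanone
Conditions: poly-D-leucine, urea·H2O2, DBU, THF, rt
Reagents that add atoms: urea–hydrogen peroxide, NC(N)=O.OO
Why: Juliá–Colonna epoxidation (conjugate addition of hydroperoxide, then ring closure) within the helical polyamino acid. Poly-D-leucine should deliver the (2S,3R)-epoxide, which fixes C3 of the flavan and the centre that step 5 inverts into C4; the E-alkene gives the trans epoxide.

Step 4
Reactants: 5 the epoxy ketone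
Product: 6 (R)-[3,4-bis(benzyloxy)phenyl]{(2R,3R)-3-[2,4-bis(tosyloxy)phenyl]oxiran-2-yl}methanol
Conditions: NaBH4, CeCl3·7H2O, MeOH/THF, −78 °C
Reagents that add atoms: none
Why: Luche reduction; hydride adds to the cerium-chelated epoxy ketone anti to the epoxide carbon and should give the anti (erythro) epoxy alcohol. The carbinol configuration is not carried into the target (step 6 re-forms this centre), but the hydroxyl is needed to direct step 5.

Step 5
Reactants: 6 the epoxy alcohol; 7 ethynyl(trimethyl)silane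
Product: 8 (1R,2S,3R)-1-[3,4-bis(benzyloxy)phenyl]-3-[2,4-bis(tosyloxy)phenyl]-5-(trimethylsilyl)pent-4-yne-1,2-diol
Conditions: 7, n-BuLi, toluene, 0 °C; Et2AlCl; then 6, 0 °C → rt; KNaC4H4O6 (aq) work-up
Reagents that add atoms: diethyl[(trimethylsilyl)ethynyl]aluminium (made in the flask from 7), CC[Al](CC)C#C[Si](C)(C)C
Why: Opening of a 2,3-epoxy alcohol by an alkynylalane at the carbon remote from the carbinol, here also the benzylic one; the aluminium alkoxide activates the epoxide. SN2 inversion at this carbon sets C4 of the flavan syn to the C3 oxygen (3,4-cis after ring closure), and the electron-poor ring A suppresses a cationic pathway.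

Step 6
Reactants: 8 the alkynyl diol
Product: 10 (2R,3S,4S)-2-[3,4-bis(benzyloxy)phenyl]-4-ethynyl-3,4-dihydro-2H-chromene-3,7-diol, via tetraol 9 (not isolated)
Conditions: KOH (aq), 1,4-dioxane, 70 °C; then HCl, MeOH (0.01 M), rt
Reagents that add atoms: none
Why: Hydroxide cleaves both aryl sulfonates at sulfur and the C–Si bond. Acid then ionises the C1 carbinol of 9 to a 3,4-bis(benzyloxy)benzyl cation, which the ortho phenol captures in a 6-exo closure through a chair-like transition state with ring B and the C3 hydroxyl equatorial, so that C2 should be set 2,3-trans (R). Both C1 epimers of 9 converge on the same cation, and C3 and C4 are not involved.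

Step 7
Reactants: 10 the flavan diol
Product: 11 (2R,3S,4S)-3,7-bis(benzyloxy)-2-[3,4-bis(benzyloxy)phenyl]-4-ethynyl-3,4-dihydro-2H-chromene
Conditions: NaH (2.2 equiv), BnBr, Bu4NI (cat.), THF/DMF, 0 °C
Reagents that add atoms: benzyl bromide, BrCc1ccccc1
Why: Williamson etherification of the phenoxide and the secondary alkoxide. At 0 °C with a controlled amount of base the alkyne C–H is not deprotonated.

Step 8
Reactants: 11 the terminal alkyne
Product: 13 [({(2R,3S,4S)-3,7-bis(benzyloxy)-2-[3,4-bis(benzyloxy)phenyl]-3,4-dihydro-2H-chromen-4-yl}ethynyl)oxy]tri(propan-2-yl)silane (fragment 1), via lithium ynolate 12 (not isolated)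
Conditions: n-BuLi, THF, −78 °C; LiOOt-Bu (from t-BuOOH, LiN(SiMe3)2), −78 → 0 °C; i-Pr3SiOTf, −78 °C
Reagents that add atoms: lithium tert-butyl peroxide, [Li+].CC(C)(C)O[O-]; triisopropylsilyl trifluoromethanesulfonate, CC(C)[Si](C(C)C)(C(C)C)OS(=O)(=O)C(F)(F)F
Why: Known route to siloxyalkynes: the deprotonated alkyne attacks the peroxide oxygen and gives the ynolate, and the bulky silyl triflate silylates it on oxygen and not on carbon. One equivalent of base removes only the alkyne C–H, so C4 is untouched.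

Step 9
Reactants: 14 3,4-bis(benzyloxy)benzaldehyde
Product: 15 rac-1-[3,4-bis(benzyloxy)phenyl]prop-2-en-1-ol
Conditions: CH2=CHMgBr, THF, −78 → 0 °C
Reagents that add atoms: vinylmagnesium bromide, C=C[Mg]Br
Why: Grignard 1,2-addition. The racemic carbinol is sufficient, because this centre becomes an alkene carbon in step 10.

Step 10
Reactants: 15 the allylic alcohol
Product: 17 ethyl (4E)-5-[3,4-bis(benzyloxy)phenyl]pent-4-enoate, via ketene acetal 16 (not isolated)
Conditions: MeC(OEt)3, EtCO2H (cat.), 135 °C (−EtOH)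
Reagents that add atoms: triethyl orthoacetate, CCOC(C)(OCC)OCC
Why: Johnson–Claisen rearrangement; the chair transition state with the aryl group equatorial gives the E-alkene and adds the two carbons that become C4a(D) and C5(D).

Step 11
Reactants: 17 the E-alkene
Product: 18 ethyl 3-{(2S,3S)-3-[3,4-bis(benzyloxy)phenyl]oxiran-2-yl}propanoate
Conditions: L-fructose-derived ketone of the Shi epoxidation (0.3 equiv), Oxone (2KHSO5·KHSO4·K2SO4), K2CO3, Bu4NHSO4, Na2B4O7 buffer, MeCN/CH2(OMe)2/H2O, 0 °C
Reagents that add atoms: potassium peroxymonosulfate (oxidant of Oxone), [K+].[O-]S(=O)(=O)OO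
Why: Shi epoxidation; the chiral dioxirane transfers oxygen to the trans-styrenyl alkene through a spiro transition state, and the L-series ketone should give the (S,S)-epoxide. This sets C3(F) directly and C2(F) after the inversion of step 12; the basic buffer protects the acid-labile aryl epoxide.

Step 12
Reactants: 18 the epoxy ester
Product: 20 (5S,6R)-6-[3,4-bis(benzyloxy)phenyl]-5-hydroxyoxan-2-one, via epoxy acid 19 (not isolated)
Conditions: LiOH, THF/H2O, 0 °C; AcOH; then CSA (cat.), CH2Cl2, 0 °C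
Reagents that add atoms: lithium hydroxide, [Li+].[OH-]
Why: Saponification, then acid-promoted lactonisation in which the carboxyl group opens the epoxide at the benzylic carbon (6-endo, favoured by the electron-rich aryl group) with inversion. This gives the trans relationship of C2(F) and C3(F) and differentiates the two oxygens; the trans lactone is also the one favoured if the opening has cationic character.

Step 13
Reactants: 20 the hydroxy lactone
Product: 21 (5S,6R)-5-(benzyloxy)-6-[3,4-bis(benzyloxy)phenyl]oxan-2-one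
Conditions: BnBr, Ag2O, Bu4NI (cat.), CH2Cl2, rt, dark
Reagents that add atoms: benzyl bromide, BrCc1ccccc1
Why: Silver oxide-mediated benzylation under nearly neutral conditions, which avoids both base-induced translactonisation to the five-membered lactone and acid ionisation of the benzylic lactone C–O bond.

Step 14
Reactants: 21 the benzyl lactone
Product: 24 (4S,5R)-4-(benzyloxy)-5-[3,4-bis(benzyloxy)phenyl]-5-[(tert-butyldimethylsilyl)oxy]pentanoic acid, via lithium hydroxy carboxylate 22 (not isolated), via bis-silylated acid 23 (not isolated)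
Conditions: LiOH, THF/H2O, rt; then TBSCl, imidazole, DMF; then AcOH/THF/H2O, 0 °C
Reagents that add atoms: lithium hydroxide, [Li+].[OH-]; tert-butyl(chloro)dimethylsilane, CC(C)(C)[Si](C)(C)Cl
Why: Lactone hydrolysis, silylation of hydroxyl and carboxylate while the salt cannot relactonise, and selective hydrolysis of the labile silyl ester. No stereocentre is touched.

Step 15
Reactants: 24 the silyloxy acid; 25 ethoxyethyne
Product: 28 4-{(2S,3R)-2-(benzyloxy)-3-[3,4-bis(benzyloxy)phenyl]-3-[(tert-butyldimethylsilyl)oxy]propyl}-3-ethoxycyclobut-2-en-1-one, via acid chloride 26 (not isolated), via ketene 27 (not isolated)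
Conditions: Me2C=C(Cl)NMe2, CH2Cl2, 0 °C; then 25 (3 equiv), Et3N (slow addition), Et2O, rt
Reagents that add atoms: none
Why: Ketene–alkoxyalkyne [2+2] cycloaddition. The chloroenamine gives 26 without acid, Et3N gives 27, and the ketene carbonyl carbon bonds to the unsubstituted, nucleophilic carbon of 25 while the alpha-carbon bonds to the ethoxy carbon, which gives the 4-alkyl-3-ethoxy pattern. The new ring carbon is formed without control, which does not matter (see the remark).

Step 16
Reactants: 28 the silyloxy cyclobutenone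
Product: 30 (3R,4S)-4-(benzyloxy)-3-[3,4-bis(benzyloxy)phenyl]-2-oxabicyclo[4.2.0]oct-1(8)-en-7-one (fragment 2), via hydroxy cyclobutenone 29 (not isolated)
Conditions: HF·pyridine, pyridine, THF, 0 °C; then PPTS (cat.), 5 Å MS, toluene, 50 °C
Reagents that add atoms: none
Why: Desilylation, then acid-catalysed alkoxy exchange on the vinylogous ester: the tethered hydroxyl adds to C3 of the cyclobutenone and ethanol is lost, closing the six-membered ring F. The C2(F)–O bond is not broken, so its configuration is retained.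

Step 17
Reactants: 13 fragment 1; 30 fragment 2
Product: 35 (2R,3S)-3-(benzyloxy)-6-{(2R,3S,4R)-3,7-bis(benzyloxy)-2-[3,4-bis(benzyloxy)phenyl]-3,4-dihydro-2H-chromen-4-yl}-2-[3,4-bis(benzyloxy)phenyl]-7-{[tri(propan-2-yl)silyl]oxy}-3,4-dihydro-2H-chromen-5-ol, via vinylketene 31 (not isolated), via 2-vinylcyclobutenone 32 (not isolated), via dienylketene 33 (not isolated), via cyclohexadienone 34 (not isolated)
Conditions: 30 (1.3 equiv), toluene (0.2 M), 80 → 110 °C, sealed tube, Ar
Reagents that add atoms: none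
Why: Danheiser benzannulation of a cyclobutenone with a siloxyalkyne, applied to a ring-fused 3-alkoxycyclobutenone. Heating opens 30 by 4-electron electrocyclic cleavage of the C5(D)–C4a(D) bond, the ring CH2 turning outward, to vinylketene 31, whose alkene is the C8a(D)=C4a(D) enol ether of ring F; both epimers of 30 give the same 31. The ketene adds to the alkyne of 13 in a [2+2] step in which the electrophilic ketene carbon (future C5(D)) bonds to the alkyne carbon that carries flavan C4 (future C6(D)), the nucleophilic end of the oxygen-polarised ynol ether, and the ketene alpha-carbon (future C8(D)) bonds to the siloxy carbon (future C7(D)), giving 32. 32 opens reversibly to dienylketene 33, and the isomer with the pyranyl group cis to the ketene closes ring D by a disrotatory 6-electron electrocyclisation that re-forms C4a(D)–C5(D); the resulting cyclohexadienone 34 tautomerises to the phenol. No stereocentre is formed: the ring-fusion centre of 30 becomes aromatic and the five preset centres meet only neutral toluene. The step needs regioselectivity in the ketene–alkyne union, which the siloxy group secures electronically, and since every ring D substituent is placed by atom mapping a 4-to-8 isomer cannot arise; it also needs the ketene to be trapped faster than it dimerises, which the electron-rich alkyne should ensure.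

Step 18
Reactants: 35 the benzannulation product
Product: 36 (2R,3S)-3-(benzyloxy)-6-{(2R,3S,4R)-3,7-bis(benzyloxy)-2-[3,4-bis(benzyloxy)phenyl]-3,4-dihydro-2H-chromen-4-yl}-2-[3,4-bis(benzyloxy)phenyl]-3,4-dihydro-2H-chromene-5,7-diol
Conditions: Bu4NF, AcOH, THF, 0 °C
Reagents that add atoms: none
Why: Fluoride cleaves the aryl silyl ether; buffering with acetic acid keeps the electron-rich diphenol from oxidising as its anion.

Step 19
Reactants: 36 the hepta-O-benzyl dimer
Product: 37 (2R,3S)-2-(3,4-dihydroxyphenyl)-6-[(2R,3S,4R)-2-(3,4-dihydroxyphenyl)-3,7-dihydroxy-3,4-dihydro-2H-chromen-4-yl]-3,4-dihydro-2H-chromene-3,5,7-triol (target)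
Conditions: H2 (1 atm), Pd(OH)2/C, THF/MeOH, rt
Reagents that add atoms: none
Why: Hydrogenolysis of seven benzyl ethers under neutral conditions, which should leave the interflavan bond and the benzylic C2–O1 bonds of both pyran rings intact.

## Compound list

1 | 2,4-dihydroxybenzaldehyde | O=Cc1ccc(O)cc1O | starting material
2 | 4-formyl-1,3-phenylene bis(4-methylbenzenesulfonate) | O=Cc1ccc(OS(=O)(=O)c2ccc(C)cc2)cc1OS(=O)(=O)c1ccc(C)cc1 | intermediate
3 | 1-[3,4-bis(benzyloxy)phenyl]ethan-1-one | CC(=O)c1ccc(OCc2ccccc2)c(OCc2ccccc2)c1 | starting material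
4 | 4-{(1E)-3-[3,4-bis(benzyloxy)phenyl]-3-oxoprop-1-en-1-yl}-1,3-phenylene bis(4-methylbenzenesulfonate) | O=C(/C=C/c1ccc(OS(=O)(=O)c2ccc(C)cc2)cc1OS(=O)(=O)c1ccc(C)cc1)c1ccc(OCc2ccccc2)c(OCc2ccccc2)c1 | intermediate
5 | [3,4-bis(benzyloxy)phenyl]{(2S,3R)-3-[2,4-bis(tosyloxy)phenyl]oxiran-2-yl}methanone | O=C(c1ccc(OCc2ccccc2)c(OCc2ccccc2)c1)[C@H]1O[C@@H]1c1ccc(OS(=O)(=O)c2ccc(C)cc2)cc1OS(=O)(=O)c1ccc(C)cc1 | intermediate
6 | (R)-[3,4-bis(benzyloxy)phenyl]{(2R,3R)-3-[2,4-bis(tosyloxy)phenyl]oxiran-2-yl}methanol | O[C@H](c1ccc(OCc2ccccc2)c(OCc2ccccc2)c1)[C@H]1O[C@@H]1c1ccc(OS(=O)(=O)c2ccc(C)cc2)cc1OS(=O)(=O)c1ccc(C)cc1 | intermediate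
7 | ethynyl(trimethyl)silane | C#C[Si](C)(C)C | starting material
8 | (1R,2S,3R)-1-[3,4-bis(benzyloxy)phenyl]-3-[2,4-bis(tosyloxy)phenyl]-5-(trimethylsilyl)pent-4-yne-1,2-diol | O[C@H](c1ccc(OCc2ccccc2)c(OCc2ccccc2)c1)[C@@H](O)[C@H](c1ccc(OS(=O)(=O)c2ccc(C)cc2)cc1OS(=O)(=O)c1ccc(C)cc1)C#C[Si](C)(C)C | intermediate
9 | (1R,2S,3S)-1-[3,4-bis(benzyloxy)phenyl]-3-(2,4-dihydroxyphenyl)pent-4-yne-1,2-diol | O[C@H](c1ccc(OCc2ccccc2)c(OCc2ccccc2)c1)[C@@H](O)[C@H](c1ccc(O)cc1O)C#C | intermediate (not isolated)
10 | (2R,3S,4S)-2-[3,4-bis(benzyloxy)phenyl]-4-ethynyl-3,4-dihydro-2H-chromene-3,7-diol | Oc1ccc2c(c1)O[C@H](c1ccc(OCc3ccccc3)c(OCc3ccccc3)c1)[C@@H](O)[C@H]2C#C | intermediate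
11 | (2R,3S,4S)-3,7-bis(benzyloxy)-2-[3,4-bis(benzyloxy)phenyl]-4-ethynyl-3,4-dihydro-2H-chromene | c9ccccc9COc1ccc2c(c1)O[C@H](c3ccc(OCc9ccccc9)c(OCc9ccccc9)c3)[C@@H](OCc9ccccc9)[C@H]2C#C | intermediate
12 | lithium 2-{(2R,3S,4S)-3,7-bis(benzyloxy)-2-[3,4-bis(benzyloxy)phenyl]-3,4-dihydro-2H-chromen-4-yl}ethyn-1-olate | c9ccccc9COc1ccc2c(c1)O[C@H](c3ccc(OCc9ccccc9)c(OCc9ccccc9)c3)[C@@H](OCc9ccccc9)[C@H]2C#C[O-].[Li+] | intermediate (not isolated)
13 | [({(2R,3S,4S)-3,7-bis(benzyloxy)-2-[3,4-bis(benzyloxy)phenyl]-3,4-dihydro-2H-chromen-4-yl}ethynyl)oxy]tri(propan-2-yl)silane (fragment 1) | c9ccccc9COc1ccc2c(c1)O[C@H](c3ccc(OCc9ccccc9)c(OCc9ccccc9)c3)[C@@H](OCc9ccccc9)[C@H]2C#CO[Si](C(C)C)(C(C)C)C(C)C | intermediate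
14 | 3,4-bis(benzyloxy)benzaldehyde | O=Cc1ccc(OCc2ccccc2)c(OCc2ccccc2)c1 | starting material
15 | rac-1-[3,4-bis(benzyloxy)phenyl]prop-2-en-1-ol | C=CC(O)c1ccc(OCc2ccccc2)c(OCc2ccccc2)c1 | intermediate
16 | rac-1,2-bis(benzyloxy)-4-{1-[(1-ethoxyethenyl)oxy]prop-2-en-1-yl}benzene | C=CC(OC(=C)OCC)c1ccc(OCc2ccccc2)c(OCc2ccccc2)c1 | intermediate (not isolated)
17 | ethyl (4E)-5-[3,4-bis(benzyloxy)phenyl]pent-4-enoate | CCOC(=O)CC/C=C/c1ccc(OCc2ccccc2)c(OCc2ccccc2)c1 | intermediate
18 | ethyl 3-{(2S,3S)-3-[3,4-bis(benzyloxy)phenyl]oxiran-2-yl}propanoate | CCOC(=O)CC[C@@H]1O[C@H]1c1ccc(OCc2ccccc2)c(OCc2ccccc2)c1 | intermediate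
19 | 3-{(2S,3S)-3-[3,4-bis(benzyloxy)phenyl]oxiran-2-yl}propanoic acid | OC(=O)CC[C@@H]1O[C@H]1c1ccc(OCc2ccccc2)c(OCc2ccccc2)c1 | intermediate (not isolated)
20 | (5S,6R)-6-[3,4-bis(benzyloxy)phenyl]-5-hydroxyoxan-2-one | O=C1CC[C@H](O)[C@@H](c2ccc(OCc3ccccc3)c(OCc3ccccc3)c2)O1 | intermediate
21 | (5S,6R)-5-(benzyloxy)-6-[3,4-bis(benzyloxy)phenyl]oxan-2-one | O=C1CC[C@H](OCc2ccccc2)[C@@H](c2ccc(OCc3ccccc3)c(OCc3ccccc3)c2)O1 | intermediate
22 | lithium (4S,5R)-4-(benzyloxy)-5-[3,4-bis(benzyloxy)phenyl]-5-hydroxypentanoate | [Li+].[O-]C(=O)CC[C@H](OCc1ccccc1)[C@H](O)c1ccc(OCc2ccccc2)c(OCc2ccccc2)c1 | intermediate (not isolated)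
23 | tert-butyldimethylsilyl (4S,5R)-4-(benzyloxy)-5-[3,4-bis(benzyloxy)phenyl]-5-[(tert-butyldimethylsilyl)oxy]pentanoate | CC(C)(C)[Si](C)(C)OC(=O)CC[C@H](OCc1ccccc1)[C@H](O[Si](C)(C)C(C)(C)C)c1ccc(OCc2ccccc2)c(OCc2ccccc2)c1 | intermediate (not isolated)
24 | (4S,5R)-4-(benzyloxy)-5-[3,4-bis(benzyloxy)phenyl]-5-[(tert-butyldimethylsilyl)oxy]pentanoic acid | OC(=O)CC[C@H](OCc1ccccc1)[C@H](O[Si](C)(C)C(C)(C)C)c1ccc(OCc2ccccc2)c(OCc2ccccc2)c1 | intermediate
25 | ethoxyethyne | CCOC#C | starting material
26 | (4S,5R)-4-(benzyloxy)-5-[3,4-bis(benzyloxy)phenyl]-5-[(tert-butyldimethylsilyl)oxy]pentanoyl chloride | ClC(=O)CC[C@H](OCc1ccccc1)[C@H](O[Si](C)(C)C(C)(C)C)c1ccc(OCc2ccccc2)c(OCc2ccccc2)c1 | intermediate (not isolated)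
27 | (4S,5R)-4-(benzyloxy)-5-[3,4-bis(benzyloxy)phenyl]-5-[(tert-butyldimethylsilyl)oxy]pent-1-en-1-one | O=C=CC[C@H](OCc1ccccc1)[C@H](O[Si](C)(C)C(C)(C)C)c1ccc(OCc2ccccc2)c(OCc2ccccc2)c1 | intermediate (not isolated)
28 | 4-{(2S,3R)-2-(benzyloxy)-3-[3,4-bis(benzyloxy)phenyl]-3-[(tert-butyldimethylsilyl)oxy]propyl}-3-ethoxycyclobut-2-en-1-one (both C4 epimers) | CCOC1=CC(=O)C1C[C@H](OCc1ccccc1)[C@H](O[Si](C)(C)C(C)(C)C)c1ccc(OCc2ccccc2)c(OCc2ccccc2)c1 | intermediate
29 | 4-{(2S,3R)-2-(benzyloxy)-3-[3,4-bis(benzyloxy)phenyl]-3-hydroxypropyl}-3-ethoxycyclobut-2-en-1-one (both C4 epimers) | CCOC1=CC(=O)C1C[C@H](OCc1ccccc1)[C@H](O)c1ccc(OCc2ccccc2)c(OCc2ccccc2)c1 | intermediate (not isolated)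
30 | (3R,4S)-4-(benzyloxy)-3-[3,4-bis(benzyloxy)phenyl]-2-oxabicyclo[4.2.0]oct-1(8)-en-7-one (fragment 2; both C6 epimers) | O=C1C=C2O[C@H](c4ccc(OCc9ccccc9)c(OCc9ccccc9)c4)[C@@H](OCc9ccccc9)CC12 | intermediate
31 | 2-{(2R,3S)-3-(benzyloxy)-2-[3,4-bis(benzyloxy)phenyl]-3,4-dihydro-2H-pyran-6-yl}ethen-1-one | O=C=CC1=CC[C@H](OCc9ccccc9)[C@@H](c4ccc(OCc9ccccc9)c(OCc9ccccc9)c4)O1 | intermediate (not isolated)
32 | 4-{(2R,3S)-3-(benzyloxy)-2-[3,4-bis(benzyloxy)phenyl]-3,4-dihydro-2H-pyran-6-yl}-2-{(2R,3S,4R)-3,7-bis(benzyloxy)-2-[3,4-bis(benzyloxy)phenyl]-3,4-dihydro-2H-chromen-4-yl}-3-{[tri(propan-2-yl)silyl]oxy}cyclobut-2-en-1-one (both C4 epimers) | c9ccccc9COc1ccc2c(c1)O[C@H](c3ccc(OCc9ccccc9)c(OCc9ccccc9)c3)[C@@H](OCc9ccccc9)[C@H]2C1=C(O[Si](C(C)C)(C(C)C)C(C)C)C(C5=CC[C@H](OCc9ccccc9)[C@@H](c4ccc(OCc9ccccc9)c(OCc9ccccc9)c4)O5)C1=O | intermediate (not isolated)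
33 | (3E)-4-{(2R,3S)-3-(benzyloxy)-2-[3,4-bis(benzyloxy)phenyl]-3,4-dihydro-2H-pyran-6-yl}-2-{(2R,3S,4R)-3,7-bis(benzyloxy)-2-[3,4-bis(benzyloxy)phenyl]-3,4-dihydro-2H-chromen-4-yl}-3-{[tri(propan-2-yl)silyl]oxy}buta-1,3-dien-1-one | c9ccccc9COc1ccc2c(c1)O[C@H](c3ccc(OCc9ccccc9)c(OCc9ccccc9)c3)[C@@H](OCc9ccccc9)[C@H]2C(=C=O)/C(O[Si](C(C)C)(C(C)C)C(C)C)=C\C5=CC[C@H](OCc9ccccc9)[C@@H](c4ccc(OCc9ccccc9)c(OCc9ccccc9)c4)O5 | intermediate (not isolated)
34 | (2R,3S)-3-(benzyloxy)-6-{(2R,3S,4R)-3,7-bis(benzyloxy)-2-[3,4-bis(benzyloxy)phenyl]-3,4-dihydro-2H-chromen-4-yl}-2-[3,4-bis(benzyloxy)phenyl]-7-{[tri(propan-2-yl)silyl]oxy}-2,3,4,4a-tetrahydro-5H-chromen-5-one (both C4a epimers) | c9ccccc9COc1ccc2c(c1)O[C@H](c3ccc(OCc9ccccc9)c(OCc9ccccc9)c3)[C@@H](OCc9ccccc9)[C@H]2C1=C(O[Si](C(C)C)(C(C)C)C(C)C)C=C5O[C@H](c4ccc(OCc9ccccc9)c(OCc9ccccc9)c4)[C@@H](OCc9ccccc9)CC5C1=O | intermediate (not isolated)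
35 | (2R,3S)-3-(benzyloxy)-6-{(2R,3S,4R)-3,7-bis(benzyloxy)-2-[3,4-bis(benzyloxy)phenyl]-3,4-dihydro-2H-chromen-4-yl}-2-[3,4-bis(benzyloxy)phenyl]-7-{[tri(propan-2-yl)silyl]oxy}-3,4-dihydro-2H-chromen-5-ol | c9ccccc9COc1ccc2c(c1)O[C@H](c3ccc(OCc9ccccc9)c(OCc9ccccc9)c3)[C@@H](OCc9ccccc9)[C@H]2c5c(O[Si](C(C)C)(C(C)C)C(C)C)cc6c(c5O)C[C@H](OCc9ccccc9)[C@@H](c4ccc(OCc9ccccc9)c(OCc9ccccc9)c4)O6 | intermediate
36 | (2R,3S)-3-(benzyloxy)-6-{(2R,3S,4R)-3,7-bis(benzyloxy)-2-[3,4-bis(benzyloxy)phenyl]-3,4-dihydro-2H-chromen-4-yl}-2-[3,4-bis(benzyloxy)phenyl]-3,4-dihydro-2H-chromene-5,7-diol | c9ccccc9COc1ccc2c(c1)O[C@H](c3ccc(OCc9ccccc9)c(OCc9ccccc9)c3)[C@@H](OCc9ccccc9)[C@H]2c5c(O)cc6c(c5O)C[C@H](OCc9ccccc9)[C@@H](c4ccc(OCc9ccccc9)c(OCc9ccccc9)c4)O6 | intermediate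
37 | (2R,3S)-2-(3,4-dihydroxyphenyl)-6-[(2R,3S,4R)-2-(3,4-dihydroxyphenyl)-3,7-dihydroxy-3,4-dihydro-2H-chromen-4-yl]-3,4-dihydro-2H-chromene-3,5,7-triol | Oc1ccc2c(c1)O[C@H](c1ccc(O)c(O)c1)[C@@H](O)[C@H]2c1c(O)cc2c(c1O)C[C@H](O)[C@@H](c1ccc(O)c(O)c1)O2 | target

## Step count and least certain steps

Total: 19 steps. Longest linear sequence: 11 steps (steps 1–8, then 17–19; steps 9–16, then 17–19, are equally long).

**Step 17 (key step).** Ring opening of the vinylogous-ester cyclobutenone 30 may need a temperature at which siloxyalkyne 13 rearranges by silyl migration from oxygen to carbon, or vinylketene 31 may dimerise before the hindered alkyne traps it. Fallback: 31 is released slowly and at lower temperature from a different precursor. It sets out from lactone 21. KN(SiMe3)2 and (PhO)2P(O)Cl (THF/HMPA, −78 °C) give the ketene acetal phosphate (2R,3S)-3-(benzyloxy)-2-[3,4-bis(benzyloxy)phenyl]-3,4-dihydro-2H-pyran-6-yl diphenyl phosphate F1. Negishi coupling of F1 with the zinc acetylide of tert-butoxyethyne (n-BuLi, ZnCl2; zerovalent palladium, Pd(PPh3)4) gives the tert-butyl ynol ether (2R,3S)-3-(benzyloxy)-2-[3,4-bis(benzyloxy)phenyl]-6-(tert-butoxyethynyl)-3,4-dihydro-2H-pyran F2. Warmed with 13 in toluene at 60–80 °C, F2 undergoes retro-ene fragmentation to 31, which enters the same [2+2], ring-opening and electrocyclisation sequence; the route is rejoined at 35.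

**Step 6.** Capture of the benzylic cation may show poor facial selectivity, so that the 2,3-cis isomer forms alongside, because the two chair-like transition states differ little; the free resorcinol ring may also be alkylated intermolecularly. Fallback: a stereospecific closure with inversion on the other carbinol epimer. It sets out from 5. CBS reduction with (S)-2-methyl-CBS-oxazaborolidine and catecholborane (catalyst control, aryl as the large group) should give the threo epoxy alcohol (S)-[3,4-bis(benzyloxy)phenyl]{(2R,3R)-3-[2,4-bis(tosyloxy)phenyl]oxiran-2-yl}methanol F3. The alkynylalane of step 5 opens F3 to (1S,2S,3R)-1-[3,4-bis(benzyloxy)phenyl]-3-[2,4-bis(tosyloxy)phenyl]-5-(trimethylsilyl)pent-4-yne-1,2-diol F4, and aqueous KOH in dioxane gives (1S,2S,3S)-1-[3,4-bis(benzyloxy)phenyl]-3-(2,4-dihydroxyphenyl)pent-4-yne-1,2-diol F5. Mitsunobu etherification (PPh3, DIAD, THF, 0 °C) lets the ortho phenol displace the activated benzylic hydroxyl with inversion, and the route is rejoined at 10.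

**Step 5.** The opening may be slow or regiochemically mixed, because the ortho sulfonate shields the benzylic carbon and the alane is a modest nucleophile. Fallback: a borate nucleophile on the O-silylated epoxide. It sets out from 6. Et3SiCl and imidazole give {(R)-[3,4-bis(benzyloxy)phenyl][(2S,3R)-3-(2,4-bis(tosyloxy)phenyl)oxiran-2-yl]methoxy}triethylsilane F6. Yamaguchi–Hirao alkynylation (LiC≡CSiMe3 from 7 and n-BuLi, BF3·OEt2, THF, −78 °C) opens the epoxide at the benzylic carbon with inversion to (1R,2S,3R)-1-[3,4-bis(benzyloxy)phenyl]-3-[2,4-bis(tosyloxy)phenyl]-1-[(triethylsilyl)oxy]-5-(trimethylsilyl)pent-4-yn-2-ol F7. F7 is taken through the conditions of step 6, whose acid phase also cleaves the silyl ether, and the route is rejoined at 10.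

**Step 15.** The aldoketene 27 may dimerise, and acid chloride 26 may lactonise with loss of the benzyl group on the gamma-oxygen, because the ketene is generated with an amine base beside nucleophilic oxygens. Fallback: a keteniminium salt in place of the ketene. It sets out from 24. Coupling with dimethylamine (EDC·HCl, HOBt) gives (4S,5R)-4-(benzyloxy)-5-[3,4-bis(benzyloxy)phenyl]-5-[(tert-butyldimethylsilyl)oxy]-N,N-dimethylpentanamide F8. Tf2O and 2,4,6-collidine convert F8 into the keteniminium triflate F9, which does not dimerise and adds 25 in a [2+2] cycloaddition to the cyclobutenyl iminium triflate F10. Hydrolysis with aqueous NaHCO3 gives 28, where the route is rejoined.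

## Further compounds

F1 | step 17 | (2R,3S)-3-(benzyloxy)-2-[3,4-bis(benzyloxy)phenyl]-3,4-dihydro-2H-pyran-6-yl diphenyl phosphate | O=P(Oc1ccccc1)(Oc1ccccc1)OC1=CC[C@H](OCc2ccccc2)[C@@H](c2ccc(OCc3ccccc3)c(OCc3ccccc3)c2)O1
F2 | step 17 | (2R,3S)-3-(benzyloxy)-2-[3,4-bis(benzyloxy)phenyl]-6-(tert-butoxyethynyl)-3,4-dihydro-2H-pyran | CC(C)(C)OC#CC1=CC[C@H](OCc2ccccc2)[C@@H](c2ccc(OCc3ccccc3)c(OCc3ccccc3)c2)O1
F3 | step 6 | (S)-[3,4-bis(benzyloxy)phenyl]{(2R,3R)-3-[2,4-bis(tosyloxy)phenyl]oxiran-2-yl}methanol | O[C@@H](c1ccc(OCc2ccccc2)c(OCc2ccccc2)c1)[C@H]1O[C@@H]1c1ccc(OS(=O)(=O)c2ccc(C)cc2)cc1OS(=O)(=O)c1ccc(C)cc1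
F4 | step 6 | (1S,2S,3R)-1-[3,4-bis(benzyloxy)phenyl]-3-[2,4-bis(tosyloxy)phenyl]-5-(trimethylsilyl)pent-4-yne-1,2-diol | O[C@@H](c1ccc(OCc2ccccc2)c(OCc2ccccc2)c1)[C@@H](O)[C@H](c1ccc(OS(=O)(=O)c2ccc(C)cc2)cc1OS(=O)(=O)c1ccc(C)cc1)C#C[Si](C)(C)C
F5 | step 6 | (1S,2S,3S)-1-[3,4-bis(benzyloxy)phenyl]-3-(2,4-dihydroxyphenyl)pent-4-yne-1,2-diol | O[C@@H](c1ccc(OCc2ccccc2)c(OCc2ccccc2)c1)[C@@H](O)[C@H](c1ccc(O)cc1O)C#C
F6 | step 5 | {(R)-[3,4-bis(benzyloxy)phenyl][(2S,3R)-3-(2,4-bis(tosyloxy)phenyl)oxiran-2-yl]methoxy}triethylsilane | CC[Si](CC)(CC)O[C@H](c1ccc(OCc2ccccc2)c(OCc2ccccc2)c1)[C@H]1O[C@@H]1c1ccc(OS(=O)(=O)c2ccc(C)cc2)cc1OS(=O)(=O)c1ccc(C)cc1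
F7 | step 5 | (1R,2S,3R)-1-[3,4-bis(benzyloxy)phenyl]-3-[2,4-bis(tosyloxy)phenyl]-1-[(triethylsilyl)oxy]-5-(trimethylsilyl)pent-4-yn-2-ol | CC[Si](CC)(CC)O[C@H](c1ccc(OCc2ccccc2)c(OCc2ccccc2)c1)[C@@H](O)[C@H](c1ccc(OS(=O)(=O)c2ccc(C)cc2)cc1OS(=O)(=O)c1ccc(C)cc1)C#C[Si](C)(C)C
F8 | step 15 | (4S,5R)-4-(benzyloxy)-5-[3,4-bis(benzyloxy)phenyl]-5-[(tert-butyldimethylsilyl)oxy]-N,N-dimethylpentanamide | CN(C)C(=O)CC[C@H](OCc1ccccc1)[C@H](O[Si](C)(C)C(C)(C)C)c1ccc(OCc2ccccc2)c(OCc2ccccc2)c1
F9 | step 15 | N-{(4S,5R)-4-(benzyloxy)-5-[3,4-bis(benzyloxy)phenyl]-5-[(tert-butyldimethylsilyl)oxy]pent-1-en-1-ylidene}-N-methylmethanaminium trifluoromethanesulfonate | C[N+](C)=C=CC[C@H](OCc1ccccc1)[C@H](O[Si](C)(C)C(C)(C)C)c1ccc(OCc2ccccc2)c(OCc2ccccc2)c1.[O-]S(=O)(=O)C(F)(F)F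
F10 | step 15 | N-(4-{(2S,3R)-2-(benzyloxy)-3-[3,4-bis(benzyloxy)phenyl]-3-[(tert-butyldimethylsilyl)oxy]propyl}-3-ethoxycyclobut-2-en-1-ylidene)-N-methylmethanaminium trifluoromethanesulfonate | CCOC1=CC(=[N+](C)C)C1C[C@H](OCc1ccccc1)[C@H](O[Si](C)(C)C(C)(C)C)c1ccc(OCc2ccccc2)c(OCc2ccccc2)c1.[O-]S(=O)(=O)C(F)(F)F
A1 | alternative 1 | octa-O-benzyl dimer with free C3 hydroxyl and bromine at C8(D) (product of the ring C closure) | c9ccccc9COc1ccc2c(c1)O[C@H](c3ccc(OCc9ccccc9)c(OCc9ccccc9)c3)[C@@H](O)[C@H]2c5c(OCc9ccccc9)c(Br)c6c(c5OCc9ccccc9)C[C@H](OCc9ccccc9)[C@@H](c4ccc(OCc9ccccc9)c(OCc9ccccc9)c4)O6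
A2 | alternative 1 | ring A phenol carrying the trans C2–C3 epoxide (precursor of A1) | Oc1cc(OCc9ccccc9)ccc1[C@H](c5c(OCc9ccccc9)c(Br)c6c(c5OCc9ccccc9)C[C@H](OCc9ccccc9)[C@@H](c4ccc(OCc9ccccc9)c(OCc9ccccc9)c4)O6)[C@@H]1O[C@H]1c3ccc(OCc9ccccc9)c(OCc9ccccc9)c3
A3 | alternative 2 | protected dimer with ring F as the flavan-4-one | c9ccccc9COc1ccc2c(c1)O[C@H](c3ccc(OCc9ccccc9)c(OCc9ccccc9)c3)[C@@H](OCc9ccccc9)[C@H]2c5c(OCc9ccccc9)cc6c(c5OCc9ccccc9)C(=O)C[C@@H](c4ccc(OCc9ccccc9)c(OCc9ccccc9)c4)O6
A4 | alternative 2 | ring D hydroxychalcone (precursor of A3) | c9ccccc9COc1ccc2c(c1)O[C@H](c3ccc(OCc9ccccc9)c(OCc9ccccc9)c3)[C@@H](OCc9ccccc9)[C@H]2c5c(OCc9ccccc9)cc(O)c(c5OCc9ccccc9)C(=O)/C=C/c4ccc(OCc9ccccc9)c(OCc9ccccc9)c4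
A5 | alternative 3 | protected dimer with ring F as the 2H-chromene | c9ccccc9COc1ccc2c(c1)O[C@H](c3ccc(OCc9ccccc9)c(OCc9ccccc9)c3)[C@@H](OCc9ccccc9)[C@H]2c5c(OCc9ccccc9)cc6c(c5OCc9ccccc9)C=C[C@@H](c4ccc(OCc9ccccc9)c(OCc9ccccc9)c4)O6
A6 | alternative 3 | ring D vinyl arene with the chiral allyl ether on O1(F) (precursor of A5) | c9ccccc9COc1ccc2c(c1)O[C@H](c3ccc(OCc9ccccc9)c(OCc9ccccc9)c3)[C@@H](OCc9ccccc9)[C@H]2c5c(OCc9ccccc9)cc(O[C@H](c4ccc(OCc9ccccc9)c(OCc9ccccc9)c4)C=C)c(c5OCc9ccccc9)C=C
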